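(The rate constants were set for the occasion; no experiment stands behind them.)

How much of what has become Tsp, Tsp3 or Sid after 2.5 min is Tsp, and how does that share move as the charge of Sub2 goes up with Ptn held at 1.00 equiv?

| flask | Sub2 | Ptn | time |
|---|---|---|---|
| amber | 0.060 M | 1.00 equiv | 2.5 min |
| violet | 0.15 M | 1.00 equiv | 2.5 min |
| red | 0.50 M | 1.00 equiv | 2.5 min |
| ochre | 1.5 M | 1.00 equiv | 2.5 min |

- share of Tsp in all that became Tsp or Tsp3 or Sid for amber, violet, red, ochre, in this order
- how the row runs (rises all the way / rises, then falls / falls all the way / falls, then rises / hardly changes)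

- given per volume of solution although it is solid: Sub2
- at the start none of Sub2 is in solution
- "hardly changes" means that all values lie within two and a half points (for a concentration: within two and a half percent of the largest)
- run time (amber): 2.5 min

    Sub + Ptn → Sub.Ptn (k1 = 0.021 L mol⁻¹ s⁻¹)
    Sub.Ptn → Tsp (k2 = 0.0068 s⁻¹)
    Ptn + Sub.Ptn ⇌ Tsp2 (K3 = 2.1 L mol⁻¹, k3 = 0.052 L mol⁻¹ s⁻¹)
    Tsp2 → Tsp3 (k4 = 0.019 s⁻¹)
    Sub2 ⇌ Sub, rate k5*(cs5 - [Sub]) while solid is left; crystals form when [Sub] > cs5 (cs5 = 0.096 M, k5 = 0.0091 s⁻¹)
    Tsp → Sid (k6 = 5.0 × 10⁻⁴ s⁻¹)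

We follow one molecule of Sub.Ptn. It leaves for Tsp at k2 or takes up Ptn at k3·c(Ptn). Once in Tsp2, it falls back at 0.0248 s⁻¹ or goes on at 0.019 s⁻¹, so its chance of reaching Tsp3 on each visit is

p = k4/(k4 + k3/K3) = 0.434

The bench rule is that, in steady flow, products stand in the ratio of these chances:

c(Tsp3)/c(Tsp) = F·c(Ptn), with F = k3·p/k2 = 3.32 L mol⁻¹

We call F the fork number: the Tsp3 made per Tsp at unit concentration of Ptn, a selectivity factor. Dissolving Sub2 stands ahead of the fork, so F holds none of its constants. We take c(Ptn) as charged, equal to the charge of Sub2 at 1.00 equiv, which gives these shares of Tsp, with Sid neglected: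

1/(1 + F·c(Ptn)): 83.4%, 66.8%, 37.6%, 16.7%

The rule stops working where Tsp2 has not kept up. One visit to Tsp2 lasts 22.9 s on average, shorter than the run of 2.5 min, but the ratio of the two is 0.153, which is too large to ignore. We assume that c(Sub.Ptn) rises in a straight line from zero, so Tsp grows with the square of time and Tsp3 follows one visit behind. That multiplies the ratio by

f = (1 − visit/run)² = 0.719

Our reckoning for amber, violet, red and ochre is then:

1/(1 + f·F·c(Ptn)): 87.5%, 73.6%, 45.6%, 21.8%

The forecast gave 87%, 75%, 47% and 21%, a row that falls all the way, on the ground that “the Tsp3 route, second order in Ptn, increasingly outruns first-order Tsp formation”; it stands below ours in amber and ochre and above ours in violet and red.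

The simulation gives 86.4%, 73.5%, 45.6% and 20.9%, a row that falls all the way, and our amber figure stands 1.1 percentage points above it. In amber at 2.50 min, Sub.Ptn goes to Tsp 2.5 times as fast as it goes to Tsp2, counting the forward rate alone. Ochre has 25.0 times the charge of amber, yet the odds against Tsp read in each flask, divided by the fork number and the charge, come to 0.790 in amber and 0.760 in ochre.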